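I looked first for what was slow in the amber flask, and it was not the substrate: it read 35.4 % at 0.208 d and 35.5 % at 2.50 d, with a scatter of 0.5 percentage points.

| setting | amber | green | flask |
|---|---|---|---|
| substrate | 1.2 M | 0.60 M | 1.2 M |
| coupling partner | 1.8 M | 1.8 M | 1.80 M |
| remark | the very flask that is asked about, followed so far | run made earlier |  |
| time |  |  | 8.0 d |

| run | time / d | substrate / % | first product / % |
|---|---|---|---|
| amber | 0.208 | 35.4 | 13.8 |
| amber | 0.333 | 37.0 | 14.0 |
| amber | 0.500 | 36.8 | 13.1 |
| amber | 0.833 | 36.6 | 12.7 |
| amber | 1.67 | 36.4 | 11.3 |
| amber | 2.50 | 35.5 | 11.1 |
| green | 0.250 | 12.9 | 6.1 |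
| green | 0.417 | 12.8 | 6.2 |
| green | 0.625 | 13.2 | 5.0 |
| green | 1.25 | 12.9 | 4.7 |
| green | 2.08 | 12.7 | 5.1 |
| green | 3.00 | 12.8 | 3.8 |

(readings scatter by 0.5 percentage points)

- amount of substrate at 8.0 d, in percent of the substrate charged
- amount of first product at 8.0 d, in percent of the substrate charged
- amount of double product at 8.0 d, in percent of the substrate charged
- amount of triple product at 8.0 d, in percent of the substrate charged

- the numbers in the tables scatter with a standard deviation of 0.5 points

In the amber run the 6 substrate readings average 36.3 %, and in the green run 12.9 %. The natural log of one over those fractions is 1.01 and 2.05. My zero was a charge that makes no difference, with equal logs; instead the green log is twice the amber one, and the green run had twice the coupling partner per substrate.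

Across the whole amber run the substrate reading moved by 0.1 points, so an error in the time counts for little there, and the scatter of a reading shrinks in a mean of 6. But if the log goes with partner per substrate, coupling partner charged 10 % low would shift the amber substrate by 3.9 points, so partner per substrate, 1.50 in the asked flask, has to be known well.

Each log divided by its partner per substrate gave 0.676 and 0.683, with a mean of 0.679; I call this log per partner per substrate the reach. For the asked flask, which is the amber flask, it gives 36.1 % substrate.

The forecast gave 36 % substrate, 6.5 % first product, 37 % double product and 20.5 % triple product, and called its split between the last two “a guess, hence wide ranges”. The flask held 36.0 %, 5.61 %, 30.7 % and 14.9 %, in that order.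

    substrate + coupling partner → first product (k = 0.0530 /M/min)
    coupling partner + first product → double product (k = 0.176 /M/min)
    coupling partner + double product → triple product (k = 0.0605 /M/min)
    coupling partner + triple product → tetra adduct (k = 0.0435 /M/min)
    coupling partner → decomposed reagent (k = 0.00775 /min)
    first product → over-reaction product (k = 7.98 × 10⁻⁵ /min)

Coupling partner, the limiting reagent, stood at 0 % of its charge after 8.00 d, and the 36.0 % substrate puts this flask's reach at 0.682. In the neighbouring flask with 0.72 M substrate, other charges and time held, partner per substrate is 2.50, so the reach gives 18.3 % substrate left; that flask held 18.3 %.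

The numbers in the tables were computed on assumed constants, noise included.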